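Retrosynthesis: after the three benzyl ethers and the C4 ketone (carried as a carbinol) are unmasked, ring C is cut at the aryl ether bond O1–C8a; the chain is then cut at C2–C3 (Claisen condensation, followed by two ketone reductions) and at C4–C4a (Friedel–Crafts acetylation); the piperidine is cut at N1'–C6', C2'–C3' and N–CH3.
Forward: the N-methylpiperidine ring is built first on the formyl carbon of a 4-bromo-2,6-dialkoxybenzaldehyde, the three-carbon chain with ring B is then attached to ring A, and ring C is closed last by intramolecular O-arylation, followed by oxidation at C4 and debenzylation.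
Enabling feature: O1 links the C2 carbinol carbon to C8a of ring A, and C8a lies para to C6, the carbon that carries the piperidine between the oxygens at C5 and C7. The para bromine of the starting aldehyde therefore sits exactly at C8a, the two free ring carbons beside it are equivalent, and acylation of either one creates C4a.
Stereochemistry: C2' comes from addition of 4-chlorobutylmagnesium bromide to the (R)-tert-butanesulfinyl imine; C2 comes from asymmetric transfer hydrogenation with the (S,S)-TsDPEN ruthenium catalyst and survives ring closure because its C–O bond is not broken; the C4 carbinol is set anti by directed reduction and later oxidised away.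

Key step: step 11

Assumption: flavanone numbering (O1, C2, C3, C4, C4a, C5 to C8, C8a; primed numbers for the piperidine) is used for all intermediates, including open-chain ones, and the configuration of the temporary C4 carbinol is taken to be without consequence for the target because step 12 removes it.

Step 1
Reactants: 1 4-bromo-2,6-dimethoxybenzaldehyde
Product: 2 4-bromo-2,6-dihydroxybenzaldehyde
Conditions: BBr3, CH2Cl2, −78 °C → rt; H2O
Reagents that add atoms: none
Why: Lewis-acid ether cleavage, in which BBr3 binds the methoxy oxygens (helped by the neighbouring formyl group) and bromide removes both methyl groups, freeing the phenols for exchange to benzyl ethers that can be removed at the end without acid or base.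

Step 2
Reactants: 2 4-bromo-2,6-dihydroxybenzaldehyde
Product: 3 2,6-bis(benzyloxy)-4-bromobenzaldehyde
Conditions: BnBr, K2CO3, DMF, 60 °C
Reagents that add atoms: benzyl bromide, BrCc1ccccc1
Why: Williamson ether synthesis, in which both phenoxides, although hydrogen-bonded to the aldehyde, should be benzylated in a dipolar aprotic solvent with carbonate base.

Step 3
Reactants: 3 2,6-bis(benzyloxy)-4-bromobenzaldehyde; 4 (R)-2-methylpropane-2-sulfinamide
Product: 5 (R)-N-{(E)-[2,6-bis(benzyloxy)-4-bromophenyl]methylidene}-2-methylpropane-2-sulfinamide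
Conditions: Ti(OEt)4, THF, 65 °C
Reagents that add atoms: none
Why: Ti(OEt)4-mediated condensation of an aldehyde with tert-butanesulfinamide, in which the titanium alkoxide activates the hindered carbonyl and takes up the water formed, giving the E-configured N-sulfinyl aldimine.

Step 4
Reactants: 5 (R)-N-{(E)-[2,6-bis(benzyloxy)-4-bromophenyl]methylidene}-2-methylpropane-2-sulfinamide; 6 1-bromo-4-chlorobutane
Product: 8 (R)-N-{(1S)-1-[2,6-bis(benzyloxy)-4-bromophenyl]-5-chloropentyl}-2-methylpropane-2-sulfinamide, via 4-chlorobutylmagnesium bromide 7 (not isolated)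
Conditions: 6, Mg, Et2O, rt; then 5, CH2Cl2, −48 °C; aq. NH4Cl
Reagents that add atoms: none
Why: Grignard 1,2-addition to an N-tert-butanesulfinyl aldimine in a non-coordinating solvent should pass through the six-membered chair transition state with magnesium bound to the sulfinyl oxygen and the tert-butyl group equatorial, so that the sulfur auxiliary directs the alkyl group to the Si face of the imine carbon and sets the benzylic stereocenter as S, and any minor diastereomer should be separable by chromatography.

Step 5
Reactants: 8 (R)-N-{(1S)-1-[2,6-bis(benzyloxy)-4-bromophenyl]-5-chloropentyl}-2-methylpropane-2-sulfinamide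
Product: 9 (2S)-2-[2,6-bis(benzyloxy)-4-bromophenyl]-1-[(R)-tert-butanesulfinyl]piperidine
Conditions: KOtBu, THF, 0 °C → rt
Reagents that add atoms: none
Why: intramolecular N-alkylation (6-exo-tet SN2) of the potassium sulfinamide by the primary chloride closes the piperidine ring without touching the benzylic stereocenter.

Step 6
Reactants: 9 (2S)-2-[2,6-bis(benzyloxy)-4-bromophenyl]-1-[(R)-tert-butanesulfinyl]piperidine
Product: 11 (2S)-2-[2,6-bis(benzyloxy)-4-bromophenyl]-1-methylpiperidine, via (2S)-2-[2,6-bis(benzyloxy)-4-bromophenyl]piperidine hydrochloride 10 (not isolated)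
Conditions: HCl (4 M in dioxane), MeOH, 0 °C; evaporate; then aq. CH2O, NaBH(OAc)3, NaOAc, ClCH2CH2Cl, rt
Reagents that add atoms: formaldehyde, C=O
Why: acidic methanolysis cleaves the N–S bond of the sulfinamide, and reductive amination of the secondary amine with formaldehyde and NaBH(OAc)3 should install the N-methyl group while aryl bromide and benzyl ethers stay intact.

Step 7
Reactants: 11 (2S)-2-[2,6-bis(benzyloxy)-4-bromophenyl]-1-methylpiperidine; 12 acetyl chloride
Product: 13 1-{2,4-bis(benzyloxy)-6-bromo-3-[(2S)-1-methylpiperidin-2-yl]phenyl}ethan-1-one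
Conditions: SnCl4, CH2Cl2, −20 °C; then AcCl, −20 → 0 °C; aq. NaHCO3
Reagents that add atoms: none
Why: Friedel–Crafts acylation, in which the two free ring carbons are equivalent and each is ortho to one benzyloxy group and para to the other, so the acylium ion can only enter next to the bromine, while prior complexation of the amine with SnCl4 blocks N-acylation, the mild Lewis acid at low temperature should spare the benzyl ethers, and the new acyl group deactivates the ring against a second acylation.

Step 8
Reactants: 13 1-{2,4-bis(benzyloxy)-6-bromo-3-[(2S)-1-methylpiperidin-2-yl]phenyl}ethan-1-one; 14 methyl 4-(benzyloxy)benzoate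
Product: 15 1-{2,4-bis(benzyloxy)-6-bromo-3-[(2S)-1-methylpiperidin-2-yl]phenyl}-3-[4-(benzyloxy)phenyl]propane-1,3-dione
Conditions: LiN(SiMe3)2, THF, −78 °C; then 14, −78 °C → rt; AcOH
Reagents that add atoms: none
Why: crossed Claisen condensation, in which the lithium enolate of the methyl ketone attacks the non-enolisable benzoate ester and deprotonation of the resulting 1,3-diketone by the second equivalent of base drives the reaction forward.

Step 9
Reactants: 15 1-{2,4-bis(benzyloxy)-6-bromo-3-[(2S)-1-methylpiperidin-2-yl]phenyl}-3-[4-(benzyloxy)phenyl]propane-1,3-dione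
Product: 16 (3S)-1-{2,4-bis(benzyloxy)-6-bromo-3-[(2S)-1-methylpiperidin-2-yl]phenyl}-3-[4-(benzyloxy)phenyl]-3-hydroxypropan-1-one
Conditions: RuCl(p-cymene)[(S,S)-TsDPEN] (cat.), HCO2H/Et3N (5:2), DMF, 40 °C
Reagents that add atoms: none
Why: Noyori-type asymmetric transfer hydrogenation, in which the ruthenium hydride of the (S,S)-TsDPEN complex should reduce the unhindered, conjugated ring B carbonyl through the outer-sphere six-membered transition state (aryl group held against the cymene ligand) and so set the carbinol as S under catalyst control as for acetophenones, whereas the ring A carbonyl, twisted and shielded by its two ortho substituents, should react much more slowly and any diol already formed is the product of step 10.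

Step 10
Reactants: 16 (3S)-1-{2,4-bis(benzyloxy)-6-bromo-3-[(2S)-1-methylpiperidin-2-yl]phenyl}-3-[4-(benzyloxy)phenyl]-3-hydroxypropan-1-one
Product: 17 (1S,3S)-1-{2,4-bis(benzyloxy)-6-bromo-3-[(2S)-1-methylpiperidin-2-yl]phenyl}-3-[4-(benzyloxy)phenyl]propane-1,3-diol
Conditions: Me4NBH(OAc)3, MeCN/AcOH, −30 → −20 °C
Reagents that add atoms: none
Why: Evans–Saksena reduction, in which the existing carbinol exchanges an acetate on boron and delivers hydride intramolecularly through a chair transition state, so that the new carbinol is set anti (1S) by the neighbouring stereocenter, and the low temperature protects the acid-sensitive 4-alkoxybenzylic alcohol.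

Step 11
Reactants: 17 (1S,3S)-1-{2,4-bis(benzyloxy)-6-bromo-3-[(2S)-1-methylpiperidin-2-yl]phenyl}-3-[4-(benzyloxy)phenyl]propane-1,3-diol
Product: 18 (2S,4S)-5,7-bis(benzyloxy)-2-[4-(benzyloxy)phenyl]-6-[(2S)-1-methylpiperidin-2-yl]chroman-4-ol
Conditions: CuI (10 mol%), 3,4,7,8-tetramethyl-1,10-phenanthroline (20 mol%), Cs2CO3, toluene (0.02 M), 110 °C
Reagents that add atoms: none
Why: Cs2CO3 converts the carbinol next to ring B into its alkoxide, which binds phenanthroline-ligated monovalent copper; oxidative addition of the C8a–Br bond gives a trivalent copper aryl alkoxide, and C–O reductive elimination releases the aryl ether and returns monovalent copper. The closest known reaction type is the Ullmann-type copper-catalysed O-arylation of aliphatic alcohols with aryl bromides, used intramolecularly to make 2-substituted chromans from secondary 3-(2-bromoaryl)propan-1-ols. Ring C closes as a six-membered ring by attack of oxygen on the sp2 carbon C8a with the breaking C–Br bond outside the ring (formally 6-exo-trig). No stereocenter is created: the C2–O bond is never broken, so the S configuration from step 9 is retained and the anti diol gives the 2,4-cis flavan-4-ol. The step needs chemoselectivity between two hydroxyls and for one arene carbon: the hydroxyl on the carbon attached to ring A would have to close a four-membered ring, the single bromine fixes C8a, the oxygens at C5 and C7 are masked as benzyl ethers, and dilution disfavours intermolecular etherification. Oxidative addition into the electron-rich bromide is slow, which the electron-rich tetramethylphenanthroline ligand and the temperature of 110 °C are meant to offset.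

Step 12
Reactants: 18 (2S,4S)-5,7-bis(benzyloxy)-2-[4-(benzyloxy)phenyl]-6-[(2S)-1-methylpiperidin-2-yl]chroman-4-ol
Product: 19 (2S)-5,7-bis(benzyloxy)-2-[4-(benzyloxy)phenyl]-6-[(2S)-1-methylpiperidin-2-yl]chroman-4-one
Conditions: CF3CO2H (1.1 equiv), then Dess–Martin periodinane, CH2Cl2, 0 °C → rt; aq. NaHCO3
Reagents that add atoms: none
Why: Dess–Martin oxidation of a secondary benzylic alcohol, in which protonation of the tertiary amine as its trifluoroacetate keeps nitrogen away from the hypervalent iodine oxidant and the non-basic conditions avoid enolisation, ring opening of the flavanone and loss of the C2 configuration.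

Step 13
Reactants: 19 (2S)-5,7-bis(benzyloxy)-2-[4-(benzyloxy)phenyl]-6-[(2S)-1-methylpiperidin-2-yl]chroman-4-one
Product: 20 (2S)-5,7-dihydroxy-2-(4-hydroxyphenyl)-6-[(2S)-1-methylpiperidin-2-yl]chroman-4-one
Conditions: H2 (1 atm), Pd/C, EtOAc/MeOH, rt
Reagents that add atoms: none
Why: catalytic hydrogenolysis of the three aryl benzyl ethers over palladium on carbon at ambient pressure and temperature, under neutral conditions in which the benzylic C2–O1 ether, the chelated aryl ketone and the hindered benzylic C–N bond are expected to react far more slowly.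

Compound list
1 | 4-bromo-2,6-dimethoxybenzaldehyde | COc1cc(Br)cc(OC)c1C=O | starting material
2 | 4-bromo-2,6-dihydroxybenzaldehyde | Oc1cc(Br)cc(O)c1C=O | intermediate
3 | 2,6-bis(benzyloxy)-4-bromobenzaldehyde | O=Cc1c(OCc2ccccc2)cc(Br)cc1OCc1ccccc1 | intermediate
4 | (R)-2-methylpropane-2-sulfinamide | CC(C)(C)[S@@](=O)N | starting material
5 | (R)-N-{(E)-[2,6-bis(benzyloxy)-4-bromophenyl]methylidene}-2-methylpropane-2-sulfinamide | CC(C)(C)[S@@](=O)/N=C/c1c(OCc2ccccc2)cc(Br)cc1OCc1ccccc1 | intermediate
6 | 1-bromo-4-chlorobutane | ClCCCCBr | starting material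
7 | 4-chlorobutylmagnesium bromide | ClCCCC[Mg]Br | intermediate
8 | (R)-N-{(1S)-1-[2,6-bis(benzyloxy)-4-bromophenyl]-5-chloropentyl}-2-methylpropane-2-sulfinamide | CC(C)(C)[S@@](=O)N[C@@H](CCCCCl)c1c(OCc2ccccc2)cc(Br)cc1OCc1ccccc1 | intermediate
9 | (2S)-2-[2,6-bis(benzyloxy)-4-bromophenyl]-1-[(R)-tert-butanesulfinyl]piperidine | CC(C)(C)[S@@](=O)N1CCCC[C@H]1c1c(OCc2ccccc2)cc(Br)cc1OCc1ccccc1 | intermediate
10 | (2S)-2-[2,6-bis(benzyloxy)-4-bromophenyl]piperidine hydrochloride | N1CCCC[C@H]1c1c(OCc2ccccc2)cc(Br)cc1OCc1ccccc1.Cl | intermediate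
11 | (2S)-2-[2,6-bis(benzyloxy)-4-bromophenyl]-1-methylpiperidine | CN1CCCC[C@H]1c1c(OCc2ccccc2)cc(Br)cc1OCc1ccccc1 | intermediate
12 | acetyl chloride | CC(=O)Cl | starting material
13 | 1-{2,4-bis(benzyloxy)-6-bromo-3-[(2S)-1-methylpiperidin-2-yl]phenyl}ethan-1-one | CN1CCCC[C@H]1c1c(OCc2ccccc2)cc(Br)c(C(C)=O)c1OCc1ccccc1 | intermediate
14 | methyl 4-(benzyloxy)benzoate | COC(=O)c1ccc(OCc2ccccc2)cc1 | starting material
15 | 1-{2,4-bis(benzyloxy)-6-bromo-3-[(2S)-1-methylpiperidin-2-yl]phenyl}-3-[4-(benzyloxy)phenyl]propane-1,3-dione | CN1CCCC[C@H]1c1c(OCc2ccccc2)cc(Br)c(C(=O)CC(=O)c2ccc(OCc3ccccc3)cc2)c1OCc1ccccc1 | intermediate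
16 | (3S)-1-{2,4-bis(benzyloxy)-6-bromo-3-[(2S)-1-methylpiperidin-2-yl]phenyl}-3-[4-(benzyloxy)phenyl]-3-hydroxypropan-1-one | CN1CCCC[C@H]1c1c(OCc2ccccc2)cc(Br)c(C(=O)C[C@H](O)c2ccc(OCc3ccccc3)cc2)c1OCc1ccccc1 | intermediate
17 | (1S,3S)-1-{2,4-bis(benzyloxy)-6-bromo-3-[(2S)-1-methylpiperidin-2-yl]phenyl}-3-[4-(benzyloxy)phenyl]propane-1,3-diol | CN1CCCC[C@H]1c1c(OCc2ccccc2)cc(Br)c([C@@H](O)C[C@H](O)c2ccc(OCc3ccccc3)cc2)c1OCc1ccccc1 | intermediate
18 | (2S,4S)-5,7-bis(benzyloxy)-2-[4-(benzyloxy)phenyl]-6-[(2S)-1-methylpiperidin-2-yl]chroman-4-ol (2,4-cis) | CN1CCCC[C@H]1c1c(OCc3ccccc3)cc2c(c1OCc1ccccc1)[C@@H](O)C[C@@H](c1ccc(OCc3ccccc3)cc1)O2 | intermediate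
19 | (2S)-5,7-bis(benzyloxy)-2-[4-(benzyloxy)phenyl]-6-[(2S)-1-methylpiperidin-2-yl]chroman-4-one | CN1CCCC[C@H]1c1c(OCc3ccccc3)cc2c(c1OCc1ccccc1)C(=O)C[C@@H](c1ccc(OCc3ccccc3)cc1)O2 | intermediate
20 | (2S)-5,7-dihydroxy-2-(4-hydroxyphenyl)-6-[(2S)-1-methylpiperidin-2-yl]chroman-4-one | CN1CCCC[C@H]1c1c(O)cc2c(c1O)C(=O)C[C@@H](c1ccc(O)cc1)O2 | target

Total step count: 13. Longest linear sequence: 13 steps (1 to 20); compounds 4, 6, 12 and 14 are bought and enter directly.

Steps most likely to fail

Step 7 (Friedel–Crafts acetylation). The Lewis acid may strip the benzyl group from the oxygen ortho to the new ketone by chelation-assisted dealkylation, or acetyl chloride may acylate nitrogen and open the electron-rich benzylic C–N bond. The fallback sets out from 11 and uses an electrophile that needs no metal Lewis acid. Vilsmeier–Haack formylation (POCl3, DMF, 0 → 60 °C, then aq. NaOAc) should give 2,4-bis(benzyloxy)-6-bromo-3-[(2S)-1-methylpiperidin-2-yl]benzaldehyde F1. Commercial 1-[4-(benzyloxy)phenyl]ethan-1-one is deprotonated with LiN(SiMe3)2 in THF at −78 °C to lithium 1-[4-(benzyloxy)phenyl]ethen-1-olate F2, which should add to F1 to give the aldol 3-{2,4-bis(benzyloxy)-6-bromo-3-[(2S)-1-methylpiperidin-2-yl]phenyl}-1-[4-(benzyloxy)phenyl]-3-hydroxypropan-1-one F3 as a mixture of carbinol epimers. Dess–Martin oxidation of its trifluoroacetate salt then gives diketone 15, where the route is rejoined; steps 7 and 8 are replaced.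

Step 11 (copper-catalysed ring closure). Oxidative addition into the electron-rich, ortho-substituted aryl bromide may be too slow, so that reductive loss of bromine or oxidation of a carbinol takes over. The fallback sets out from diketone 15 and forms the same C8a–O1 bond at the enol oxidation level, where the bromide is activated by the ortho carbonyl group. CuI, K2CO3, DMF at 100 °C should cyclise the enolate to the flavone 5,7-bis(benzyloxy)-2-[4-(benzyloxy)phenyl]-6-[(2S)-1-methylpiperidin-2-yl]-4H-chromen-4-one F4. Asymmetric hydrogenation of the C2–C3 double bond and the carbonyl with a catalyst formed from Ru(cod)(2-methylallyl)2, a chiral N-heterocyclic carbene ligand and KOtBu under H2, a known way from flavones to cis-flavan-4-ols, should then give 18, where the route is rejoined. C2 is then set by the hydrogenation catalyst, and steps 9 to 11 are replaced.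

Step 13 (global debenzylation). Hydrogenolysis may continue past the benzyl ethers: the benzylic C2–O1 bond (directly or through the ring-opened chalcone) or the benzylic C–N bond of the piperidine, once the flanking phenols are free, can be reduced. The fallback sets out from 19 and reaches 20 directly without a reductant: BCl3 with pentamethylbenzene as benzyl cation scavenger in CH2Cl2 at −78 °C cleaves aryl benzyl ethers by Lewis-acid dealkylation, and the low temperature limits chelation-driven opening of ring C. No new compound is made on the way.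

Further compounds
F1 | step 7 | 2,4-bis(benzyloxy)-6-bromo-3-[(2S)-1-methylpiperidin-2-yl]benzaldehyde | CN1CCCC[C@H]1c1c(OCc2ccccc2)cc(Br)c(C=O)c1OCc1ccccc1
F2 | step 7 | lithium 1-[4-(benzyloxy)phenyl]ethen-1-olate | [Li]OC(=C)c1ccc(OCc2ccccc2)cc1
F3 | step 7 | 3-{2,4-bis(benzyloxy)-6-bromo-3-[(2S)-1-methylpiperidin-2-yl]phenyl}-1-[4-(benzyloxy)phenyl]-3-hydroxypropan-1-one (both carbinol epimers) | CN1CCCC[C@H]1c1c(OCc2ccccc2)cc(Br)c(C(O)CC(=O)c2ccc(OCc3ccccc3)cc2)c1OCc1ccccc1
F4 | step 11 | 5,7-bis(benzyloxy)-2-[4-(benzyloxy)phenyl]-6-[(2S)-1-methylpiperidin-2-yl]-4H-chromen-4-one | CN1CCCC[C@H]1c1c(OCc3ccccc3)cc2c(c1OCc1ccccc1)C(=O)C=C(c1ccc(OCc3ccccc3)cc1)O2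
F0 | step 13 | none | none
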